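**Retrosynthetic overview**
- 15 ⇐ 14 by loss of five O-benzyl groups. 14 ⇐ 12: the O1–C2 bond of the pyranone ring of unit 1 (the 4-methoxyphenyl flavanone) is opened by retro-oxa-Michael to a 2′-hydroxychalcone whose α-carbon C3 already carries the finished trans-flavanone of unit 2 (locants with ″).
- Feature used: in that ring O1 is the ortho-oxygen of the C4 aroyl group, and C2 is benzylic to the 4-methoxyphenyl ring and β to C4=O. The ring is therefore a latent enone O1–C8a–C4a–C4(=O)–C3=C2; C3 is α to C4=O and is set by ketonisation, steered by the neighbouring C3″/C2″ centres.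
- 12 ⇐ 9 + 4-methoxybenzaldehyde (C2=C3, aldol condensation); 9 ⇐ 5 + 8 (C3–C3″, enolate alkylation trans to the C2″ aryl group).
- 5 ⇐ chromone 3 + arylboronic acid 4 (asymmetric 1,4-addition sets C2″); 3 and 8 both come from acetophenone 1.
- Ring order: pyranone of unit 2 (as chromone, step 1), its C2″ centre (step 2), pyranone of unit 1 last (step 7).

Key step: step 7

Remark: compound 1 is taken as commercially available, and (S)-t-BuPyOX is assumed to deliver the (2R)-flavanone, as it gives R β-aryl ketones from cyclic enones; if the sense is opposite, the (R)-ligand is used.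

Step 1
Reactants: 1 1-[2,4-bis(benzyloxy)-6-hydroxyphenyl]ethan-1-one
Product: 3 5,7-bis(benzyloxy)-4H-chromen-4-one, via enaminone 2 (not isolated)
Conditions: Me2NCH(OMe)2, toluene, 100 °C; then conc. HCl, CH2Cl2, 40 °C
Reagents that add atoms: N,N-dimethylformamide dimethyl acetal, COC(OC)N(C)C
Why: Enaminone formation followed by acid-mediated addition of the phenol and loss of dimethylamine is the standard chromone synthesis from 2′-hydroxyacetophenones, and benzyl ethers should tolerate the brief acid treatment.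

Step 2
Reactants: 3 5,7-bis(benzyloxy)-4H-chromen-4-one; 4 [4-(benzyloxy)phenyl]boronic acid
Product: 5 (2R)-5,7-bis(benzyloxy)-2-[4-(benzyloxy)phenyl]chroman-4-one
Conditions: Pd(OCOCF3)2 (5 mol%), (S)-t-BuPyOX (6 mol%), NH4PF6 (30 mol%), H2O (5 equiv), ClCH2CH2Cl, 60 °C
Reagents that add atoms: none
Why: Palladium-catalysed asymmetric 1,4-addition of an arylboronic acid to a chromone (Hayashi–Miyaura-type conjugate addition with a pyridine-oxazoline ligand) should give the flavanone, the ligand choosing the face of aryl transfer to C2″ (R) and water protonating the palladium enolate.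

Step 3
Reactants: 1 1-[2,4-bis(benzyloxy)-6-hydroxyphenyl]ethan-1-one
Product: 6 1-[2,4-bis(benzyloxy)-6-(methoxymethoxy)phenyl]ethan-1-one
Conditions: NaH, MOMCl, DMF, 0 °C → rt
Reagents that add atoms: chloromethyl methyl ether, COCCl
Why: Williamson ether synthesis on the hydrogen-bonded phenoxide should mask the future O1 as the only acid-labile ether of the molecule.

Step 4
Reactants: 6 1-[2,4-bis(benzyloxy)-6-(methoxymethoxy)phenyl]ethan-1-one
Product: 8 2-bromo-1-[2,4-bis(benzyloxy)-6-(methoxymethoxy)phenyl]ethan-1-one, via silyl enol ether 7 (not isolated)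
Conditions: TMSOTf, Et3N, CH2Cl2, 0 °C; then NBS, THF, −78 °C
Reagents that add atoms: N-bromosuccinimide, O=C1CCC(=O)N1Br
Why: Soft enolisation and electrophilic α-bromination of the silyl enol ether at −78 °C should outrun bromination of the alkoxy-substituted arene.

Step 5
Reactants: 5 (2R)-5,7-bis(benzyloxy)-2-[4-(benzyloxy)phenyl]chroman-4-one; 8 2-bromo-1-[2,4-bis(benzyloxy)-6-(methoxymethoxy)phenyl]ethan-1-one
Product: 9 (2R,3S)-5,7-bis(benzyloxy)-2-[4-(benzyloxy)phenyl]-3-{2-[2,4-bis(benzyloxy)-6-(methoxymethoxy)phenyl]-2-oxoethyl}chroman-4-one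
Conditions: LiHMDS, THF, −78 °C; then 8, −78 → −30 °C
Reagents that add atoms: none
Why: Enolate alkylation (SN2 at the primary α-bromoketone) should form the C3–C3″ bond, the electrophile entering anti to the pseudo-axial C2″ aryl group so that C3″ (S) is trans, which is also the thermodynamic isomer.

Step 6
Reactants: 9 (2R,3S)-5,7-bis(benzyloxy)-2-[4-(benzyloxy)phenyl]-3-{2-[2,4-bis(benzyloxy)-6-(methoxymethoxy)phenyl]-2-oxoethyl}chroman-4-one; 10 4-methoxybenzaldehyde
Product: 12 (2R,3S)-5,7-bis(benzyloxy)-2-[4-(benzyloxy)phenyl]-3-{(E)-3-[2,4-bis(benzyloxy)-6-(methoxymethoxy)phenyl]-1-(4-methoxyphenyl)-3-oxoprop-1-en-2-yl}chroman-4-one, via aldol mesylate 11 (not isolated)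
Conditions: LiHMDS, THF, −78 °C; 10; then MsCl, Et3N, −78 → 0 °C
Reagents that add atoms: none
Why: A stepwise Claisen–Schmidt-type aldol condensation (kinetic deprotonation at the less hindered C3 methylene, aldol addition, mesylation, E1cB elimination) should give the enone, expected E with the anisyl group trans to the aroyl group; no sp3 stereocentre is made.

Step 7
Reactants: 12 (2R,3S)-5,7-bis(benzyloxy)-2-[4-(benzyloxy)phenyl]-3-{(E)-3-[2,4-bis(benzyloxy)-6-(methoxymethoxy)phenyl]-1-(4-methoxyphenyl)-3-oxoprop-1-en-2-yl}chroman-4-one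
Product: 14 (2S,3S)-5,7-bis(benzyloxy)-3-{(2R,3S)-5,7-bis(benzyloxy)-2-[4-(benzyloxy)phenyl]-4-oxochroman-3-yl}-2-(4-methoxyphenyl)chroman-4-one, via hydroxychalcone 13 (not isolated)
Conditions: CSA (0.3 equiv), MeOH–CH2Cl2 (1:4), 0 → 20 °C; cold NaHCO3 quench
Reagents that add atoms: none
Why: Acid methanolysis removes the MOM group and frees O1; protonation of the C4 carbonyl of 13 gives a hydroxyallyl cation stabilised at C2 by the 4-methoxyphenyl ring, and O1 adds to C2 in a 6-endo-trig oxa-Michael closure, the known 2′-hydroxychalcone-to-flavanone isomerisation as used for 3-substituted flavanones from α-substituted chalcones. C2 (S) should be set by 1,3-allylic strain: the C3″–H bond eclipses the C2=C3 plane beside the cis anisyl group, so the chromanone of unit 2 stands across the enone and O1 is expected to add on the face flanked by the flat C4″ carbonyl, away from the C2″ carbon that bears the aryl group. C3 (S) should be set in the ketonisation of the resulting enol: 1,2-allylic strain with the C3 substituent puts the new C2 anisyl group pseudo-axial and the proton is delivered to C3 on the opposite face, which leaves the anisyl group and unit 2 cis. The step needs facial selectivity at C2 and kinetic rather than thermodynamic control at C3; the first rests on the fixed C2″/C3″ centres, the second on catalytic acid, low temperature and a quench before the product enolises. The E and Z enones interconvert through the protonated form, and under acid unit 2 forms no enolate, so its ring is not opened.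

Step 8
Reactants: 14 (2S,3S)-5,7-bis(benzyloxy)-3-{(2R,3S)-5,7-bis(benzyloxy)-2-[4-(benzyloxy)phenyl]-4-oxochroman-3-yl}-2-(4-methoxyphenyl)chroman-4-one
Product: 15 (2S,3S)-5,7-dihydroxy-3-[(2R,3S)-5,7-dihydroxy-2-(4-hydroxyphenyl)-4-oxochroman-3-yl]-2-(4-methoxyphenyl)chroman-4-one
Conditions: H2 (1 atm), 10% Pd/C, EtOAc–MeOH, rt
Reagents that add atoms: none
Why: Hydrogenolysis of the five benzyl ethers under neutral conditions should leave the methyl ether, the ketones and the enolisable cis C2/C3 pair untouched.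

**Compound list**
1 | 1-[2,4-bis(benzyloxy)-6-hydroxyphenyl]ethan-1-one | CC(=O)c1c(O)cc(OCc2ccccc2)cc1OCc1ccccc1 | starting material
2 | (E)-1-[2,4-bis(benzyloxy)-6-hydroxyphenyl]-3-(dimethylamino)prop-2-en-1-one | CN(C)/C=C/C(=O)c1c(O)cc(OCc2ccccc2)cc1OCc1ccccc1 | intermediate
3 | 5,7-bis(benzyloxy)-4H-chromen-4-one | O=c1ccoc2cc(OCc3ccccc3)cc(OCc3ccccc3)c12 | intermediate
4 | [4-(benzyloxy)phenyl]boronic acid | OB(O)c1ccc(OCc2ccccc2)cc1 | starting material
5 | (2R)-5,7-bis(benzyloxy)-2-[4-(benzyloxy)phenyl]chroman-4-one | O=C1C[C@H](c2ccc(OCc3ccccc3)cc2)Oc2cc(OCc3ccccc3)cc(OCc3ccccc3)c12 | intermediate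
6 | 1-[2,4-bis(benzyloxy)-6-(methoxymethoxy)phenyl]ethan-1-one | CC(=O)c1c(OCOC)cc(OCc2ccccc2)cc1OCc1ccccc1 | intermediate
7 | {1-[2,4-bis(benzyloxy)-6-(methoxymethoxy)phenyl]ethenyloxy}trimethylsilane | C=C(O[Si](C)(C)C)c1c(OCOC)cc(OCc2ccccc2)cc1OCc1ccccc1 | intermediate
8 | 2-bromo-1-[2,4-bis(benzyloxy)-6-(methoxymethoxy)phenyl]ethan-1-one | BrCC(=O)c1c(OCOC)cc(OCc2ccccc2)cc1OCc1ccccc1 | intermediate
9 | (2R,3S)-5,7-bis(benzyloxy)-2-[4-(benzyloxy)phenyl]-3-{2-[2,4-bis(benzyloxy)-6-(methoxymethoxy)phenyl]-2-oxoethyl}chroman-4-one | O=C1[C@@H](CC(=O)c2c(OCOC)cc(OCc3ccccc3)cc2OCc2ccccc2)[C@H](c2ccc(OCc3ccccc3)cc2)Oc2cc(OCc3ccccc3)cc(OCc3ccccc3)c12 | intermediate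
10 | 4-methoxybenzaldehyde | COc1ccc(C=O)cc1 | starting material
11 | aldol mesylate of 9 and 10 (mixture at the two new centres) | COc1ccc(C(OS(C)(=O)=O)C(C(=O)c2c(OCOC)cc(OCc3ccccc3)cc2OCc2ccccc2)[C@@H]2C(=O)c3c(OCc4ccccc4)cc(OCc4ccccc4)cc3O[C@H]2c2ccc(OCc3ccccc3)cc2)cc1 | intermediate
12 | (2R,3S)-5,7-bis(benzyloxy)-2-[4-(benzyloxy)phenyl]-3-{(E)-3-[2,4-bis(benzyloxy)-6-(methoxymethoxy)phenyl]-1-(4-methoxyphenyl)-3-oxoprop-1-en-2-yl}chroman-4-one | COc1ccc(/C=C(\[C@@H]2C(=O)c3c(OCc4ccccc4)cc(OCc4ccccc4)cc3O[C@H]2c2ccc(OCc3ccccc3)cc2)C(=O)c2c(OCOC)cc(OCc3ccccc3)cc2OCc2ccccc2)cc1 | intermediate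
13 | (2R,3S)-5,7-bis(benzyloxy)-2-[4-(benzyloxy)phenyl]-3-{(E)-3-[2,4-bis(benzyloxy)-6-hydroxyphenyl]-1-(4-methoxyphenyl)-3-oxoprop-1-en-2-yl}chroman-4-one | COc1ccc(/C=C(\[C@@H]2C(=O)c3c(OCc4ccccc4)cc(OCc4ccccc4)cc3O[C@H]2c2ccc(OCc3ccccc3)cc2)C(=O)c2c(O)cc(OCc3ccccc3)cc2OCc2ccccc2)cc1 | intermediate
14 | (2S,3S)-5,7-bis(benzyloxy)-3-{(2R,3S)-5,7-bis(benzyloxy)-2-[4-(benzyloxy)phenyl]-4-oxochroman-3-yl}-2-(4-methoxyphenyl)chroman-4-one | COc1ccc([C@H]2Oc3cc(OCc4ccccc4)cc(OCc4ccccc4)c3C(=O)[C@H]2[C@@H]2C(=O)c3c(OCc4ccccc4)cc(OCc4ccccc4)cc3O[C@H]2c2ccc(OCc3ccccc3)cc2)cc1 | intermediate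
15 | (2S,3S)-5,7-dihydroxy-3-[(2R,3S)-5,7-dihydroxy-2-(4-hydroxyphenyl)-4-oxochroman-3-yl]-2-(4-methoxyphenyl)chroman-4-one (CNP0196568.4) | COc1ccc([C@H]2Oc3cc(O)cc(O)c3C(=O)[C@H]2[C@@H]2C(=O)c3c(O)cc(O)cc3O[C@H]2c2ccc(O)cc2)cc1 | target

**Step count and risks**
Total step count: 8. Longest linear sequence: 6 steps (1 → 3 → 5 → 9 → 12 → 14 → 15).

Steps most likely to fail:

1. Step 7. The remote unit 2 may discriminate the two faces of C2 too weakly, or acid-mediated enolisation may drain the kinetic cis isomer to trans.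

2. Step 5. The flavanone enolate may expel the aryloxide (ring opening, loss of the C2″ configuration), or it may be quenched by proton transfer from the acidic bromoketone before C-alkylation. Fallback, from 5 and 6 back to 9: the lithium enolate of 6 is silylated with excess Me2SiCl2 and the chlorosilyl enol ether is combined at −78 °C with the lithium enolate of 5; O-silylation is fast, so the enolate is short-lived. This should give the silyl bis-enol ether {1-[2,4-bis(benzyloxy)-6-(methoxymethoxy)phenyl]ethenyloxy}{[(2R)-5,7-bis(benzyloxy)-2-(4-(benzyloxy)phenyl)-2H-chromen-4-yl]oxy}dimethylsilane F1. Oxidation with (NH4)2Ce(NO3)6 and NaHCO3 in MeCN at −10 °C (silicon-tethered oxidative enolate heterocoupling) would form the C3–C3″ bond within the tether, anti to the C2″ aryl group, and give 9.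

3. Step 6. The hindered aldolate may revert before it is mesylated, and the base may also deprotonate C3″. Fallback, from 9 back to 12: a Mannich-type α-methylenation without strong base (paraformaldehyde, diisopropylammonium trifluoroacetate, THF, reflux; only the C3 methylene can eliminate) should give the α-methylene ketone (2R,3S)-5,7-bis(benzyloxy)-2-[4-(benzyloxy)phenyl]-3-{3-[2,4-bis(benzyloxy)-6-(methoxymethoxy)phenyl]-3-oxoprop-1-en-2-yl}chroman-4-one F2. A Mizoroki–Heck reaction with 4-iodoanisole (Pd(OAc)2, NaHCO3, n-Bu4NCl, DMF, 50 °C) would then place the 4-methoxyphenyl group on the terminal carbon and give 12.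

Further compounds
F1 | step 5 | {1-[2,4-bis(benzyloxy)-6-(methoxymethoxy)phenyl]ethenyloxy}{[(2R)-5,7-bis(benzyloxy)-2-(4-(benzyloxy)phenyl)-2H-chromen-4-yl]oxy}dimethylsilane | C=C(O[Si](C)(C)OC1=C[C@H](c2ccc(OCc3ccccc3)cc2)Oc2cc(OCc3ccccc3)cc(OCc3ccccc3)c12)c1c(OCOC)cc(OCc2ccccc2)cc1OCc1ccccc1
F2 | step 6 | (2R,3S)-5,7-bis(benzyloxy)-2-[4-(benzyloxy)phenyl]-3-{3-[2,4-bis(benzyloxy)-6-(methoxymethoxy)phenyl]-3-oxoprop-1-en-2-yl}chroman-4-one | C=C(C(=O)c1c(OCOC)cc(OCc2ccccc2)cc1OCc1ccccc1)[C@@H]1C(=O)c2c(OCc3ccccc3)cc(OCc3ccccc3)cc2O[C@H]1c1ccc(OCc2ccccc2)cc1
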